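## Retrosynthetic overview

1. Feature: in the styryl-bearing 2,3-dihydrobenzofuran (O1, C2, C3, benzo ring A = C3a to C7a; the 7'-hydroxy dihydrobenzofuran is primed), C3 is a benzylic carbon ortho to the phenolic O1. It is therefore the exocyclic carbon of a latent ortho-quinone methide of ring A, and C2 is the one carbon missing between C3 and O1. C3', O1' and C2' of the primed ring stand in the same relation.
2. Disconnections, last bond first: the C4–styryl bond (Suzuki coupling at a C4 bromide); then C2–C3 and O1–C2 together ([4+1] of the ring-A quinone methide with a (2S,5S)-thiolanium 4-(methoxymethoxy)benzylide); then C3–C5' (aryllithium of the primed half onto a 2-bromo-6-hydroxybenzaldehyde, hydroxyl then exchanged for sulfinate).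
3. The enantiopure primed half comes from the same [4+1] on the quinone methide of a 5-bromo-salicyl sulfone, with the antipodal (2R,5R) salt.
4. Ring order: primed dihydrofuran ring first, unprimed dihydrofuran ring second. All seven phenols travel as methoxymethyl (MOM) ethers and are freed in the last step.

Key step: step 19

Assumption: the facial sense of the thiolanium benzylide is carried over from its addition to aldehydes (the methyl group cis to the ylide carbon shields one lobe); transposed to the dihydrobenzofuran, where the aryl group outranks the ring carbon at C2, the (2R,5R) salt should give the 2R,3R ring and the (2S,5S) salt the 2S,3S ring. The route is written accordingly, and the two salts are simply exchanged if the sense proves opposite.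

## Route

Step 1
Reactants: 1 4-hydroxybenzaldehyde
Product: 2 4-(methoxymethoxy)benzaldehyde
Conditions: MOMCl, i-Pr2NEt, CH2Cl2, 0 °C to rt
Reagents that add atoms: chloromethyl methyl ether, COCCl
Why: Williamson-type O-alkylation of the phenoxide by the chloromethyl ether; the aldehyde is inert to the amine base.

Step 2
Reactants: 2 4-(methoxymethoxy)benzaldehyde
Product: 3 [4-(methoxymethoxy)phenyl]methanol
Conditions: NaBH4, MeOH, 0 °C
Reagents that add atoms: none
Why: Borohydride reduction of the aldehyde in a basic medium that leaves the acetal untouched.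

Step 3
Reactants: 3 [4-(methoxymethoxy)phenyl]methanol
Product: 4 1-(bromomethyl)-4-(methoxymethoxy)benzene
Conditions: CBr4, PPh3, CH2Cl2, 0 °C; used at once
Reagents that add atoms: carbon tetrabromide, BrC(Br)(Br)Br
Why: Appel bromination under neutral conditions spares the acid-labile acetal; the activated benzylic bromide is not stored.

Step 4
Reactants: 5 (2S,5S)-hexane-2,5-diol
Product: 6 (2S,5S)-hexane-2,5-diyl dimethanesulfonate
Conditions: MsCl, Et3N, CH2Cl2, 0 °C
Reagents that add atoms: methanesulfonyl chloride, CS(=O)(=O)Cl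
Why: Sulfonylation at oxygen of both secondary alcohols, which does not touch the carbinol centres.

Step 5
Reactants: 6 (2S,5S)-hexane-2,5-diyl dimethanesulfonate
Product: 7 (2R,5R)-2,5-dimethylthiolane
Conditions: Na2S·9H2O, DMSO, rt; distillation
Reagents that add atoms: sodium sulfide, [Na+].[Na+].[S-2]
Why: Double SN2 displacement by sulfide with inversion at both carbons turns the (2S,5S) dimesylate into the (2R,5R) thiolane.

Step 6
Reactants: 7 (2R,5R)-2,5-dimethylthiolane; 4 1-(bromomethyl)-4-(methoxymethoxy)benzene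
Product: 8 (2R,5R)-1-{[4-(methoxymethoxy)phenyl]methyl}-2,5-dimethylthiolan-1-ium tetrafluoroborate
Conditions: NaBF4, acetone, rt
Reagents that add atoms: sodium tetrafluoroborate, [Na+].F[B-](F)(F)F
Why: SN2 S-alkylation by the benzylic bromide with exchange of bromide for the non-nucleophilic tetrafluoroborate (NaBr precipitates), so the salt cannot revert; sulfur is not a stereocentre because the thiolane is C2-symmetric.

Step 7
Reactants: 9 (2R,5R)-hexane-2,5-diol
Product: 10 (2R,5R)-hexane-2,5-diyl dimethanesulfonate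
Conditions: MsCl, Et3N, CH2Cl2, 0 °C
Reagents that add atoms: methanesulfonyl chloride, CS(=O)(=O)Cl
Why: As in step 4, sulfonylation at oxygen without change at carbon.

Step 8
Reactants: 10 (2R,5R)-hexane-2,5-diyl dimethanesulfonate
Product: 11 (2S,5S)-2,5-dimethylthiolane
Conditions: Na2S·9H2O, DMSO, rt; distillation
Reagents that add atoms: sodium sulfide, [Na+].[Na+].[S-2]
Why: As in step 5, double SN2 displacement with inversion at both centres.

Step 9
Reactants: 11 (2S,5S)-2,5-dimethylthiolane; 4 1-(bromomethyl)-4-(methoxymethoxy)benzene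
Product: 12 (2S,5S)-1-{[4-(methoxymethoxy)phenyl]methyl}-2,5-dimethylthiolan-1-ium tetrafluoroborate
Conditions: NaBF4, acetone, rt
Reagents that add atoms: sodium tetrafluoroborate, [Na+].F[B-](F)(F)F
Why: As in step 6, S-alkylation with counter-ion exchange.

Step 10
Reactants: 13 5-bromobenzene-1,3-diol
Product: 14 1-bromo-3,5-bis(methoxymethoxy)benzene
Conditions: MOMCl (2.5 equiv), i-Pr2NEt, CH2Cl2, 0 °C to rt
Reagents that add atoms: chloromethyl methyl ether, COCCl
Why: Twofold O-alkylation of the resorcinol hydroxyls.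

Step 11
Reactants: 15 5-bromo-2,3-dihydroxybenzaldehyde
Product: 16 5-bromo-2-hydroxy-3-(methoxymethoxy)benzaldehyde
Conditions: NaH (2.2 equiv), DMF, 0 °C; MOMCl (1.0 equiv), 0 °C to rt; dilute HCl
Reagents that add atoms: chloromethyl methyl ether, COCCl
Why: Regioselective alkylation of the dianion at the more nucleophilic 3-phenoxide, the 2-phenoxide being delocalised into and chelated by the formyl group.

Step 12
Reactants: 14 1-bromo-3,5-bis(methoxymethoxy)benzene; 16 5-bromo-2-hydroxy-3-(methoxymethoxy)benzaldehyde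
Product: 18 4-bromo-2-{[3,5-bis(methoxymethoxy)phenyl](hydroxy)methyl}-6-(methoxymethoxy)phenol (racemic), via Grignard reagent 17 (not isolated)
Conditions: Mg, I2 (cat.), THF, reflux; then 16 (0.43 equiv), THF, 0 °C to rt; aq NH4Cl
Reagents that add atoms: none
Why: Grignard formation and 1,2-addition to the aldehyde, the first equivalent being spent on the phenol proton; the aryl bromide of 16 does not exchange with an arylmagnesium halide at 0 °C, and the new carbinol centre needs no control because step 14 erases it.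

Step 13
Reactants: 18 4-bromo-2-{[3,5-bis(methoxymethoxy)phenyl](hydroxy)methyl}-6-(methoxymethoxy)phenol
Product: 19 4-bromo-2-{[3,5-bis(methoxymethoxy)phenyl](4-methylbenzenesulfonyl)methyl}-6-(methoxymethoxy)phenol (racemic)
Conditions: p-TolSO2H (1.5 equiv), CH2Cl2, rt
Reagents that add atoms: 4-methylbenzenesulfinic acid, Cc1ccc(cc1)S(=O)O
Why: SN1-type substitution of the ortho-hydroxybenzhydrol, whose cation (a protonated quinone methide) is captured at sulfur by sulfinate; the weak sulfinic acid in an aprotic solvent should spare the MOM ethers.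

Step 14
Reactants: 19 4-bromo-2-{[3,5-bis(methoxymethoxy)phenyl](4-methylbenzenesulfonyl)methyl}-6-(methoxymethoxy)phenol; 8 (2R,5R)-1-{[4-(methoxymethoxy)phenyl]methyl}-2,5-dimethylthiolan-1-ium tetrafluoroborate
Product: 23 (2R,3R)-3-[3,5-bis(methoxymethoxy)phenyl]-5-bromo-7-(methoxymethoxy)-2-[4-(methoxymethoxy)phenyl]-2,3-dihydro-1-benzofuran, via quinone methide 20 (not isolated), via sulfonium ylide 21 (not isolated), via betaine 22 (not isolated)
Conditions: 8 (1.5 equiv), Cs2CO3 (4 equiv), CH2Cl2, 0 °C to rt; recrystallisation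
Reagents that add atoms: none
Why: Formal [4+1] annulation in which base releases quinone methide 20 and benzylide 21, conjugate addition gives betaine 22 and 5-exo-tet displacement of the thiolane closes the trans ring, the (2R,5R)-thiolane choosing the ylide face that should lead to 2R,3R; recrystallisation is planned to raise the enantiomeric purity.

Step 15
Reactants: 13 5-bromobenzene-1,3-diol
Product: 24 2-bromo-4,6-dihydroxybenzaldehyde
Conditions: POCl3, DMF, MeCN, 0 °C to rt; then H2O, 50 °C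
Reagents that add atoms: N,N-dimethylformamide, CN(C)C=O; water, O
Why: Vilsmeier–Haack formylation at the ring position para to one hydroxyl and ortho to the other, the usual site for 5-substituted resorcinols, followed by hydrolysis of the iminium salt.

Step 16
Reactants: 24 2-bromo-4,6-dihydroxybenzaldehyde
Product: 25 2-bromo-6-hydroxy-4-(methoxymethoxy)benzaldehyde
Conditions: MOMCl (1.05 equiv), i-Pr2NEt, CH2Cl2, 0 °C
Reagents that add atoms: chloromethyl methyl ether, COCCl
Why: Selective alkylation of the 4-hydroxyl, since the 6-hydroxyl is held in a hydrogen bond to the formyl group.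

Step 17
Reactants: 23 (2R,3R)-3-[3,5-bis(methoxymethoxy)phenyl]-5-bromo-7-(methoxymethoxy)-2-[4-(methoxymethoxy)phenyl]-2,3-dihydro-1-benzofuran; 25 2-bromo-6-hydroxy-4-(methoxymethoxy)benzaldehyde
Product: 28 3-bromo-2-{hydroxy[(2R,3R)-3-[3,5-bis(methoxymethoxy)phenyl]-7-(methoxymethoxy)-2-[4-(methoxymethoxy)phenyl]-2,3-dihydro-1-benzofuran-5-yl]methyl}-5-(methoxymethoxy)phenol (both carbinol epimers), via sodium phenolate 26 (not isolated), via aryllithium 27 (not isolated)
Conditions: 25 (1.5 equiv), NaH, THF, 0 °C (gives 26); separately 23, n-BuLi (1.0 equiv), THF, −78 °C (gives 27); combine at −78 °C, warm to 0 °C; aq NH4Cl; used crude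
Reagents that add atoms: none
Why: Bromine–lithium exchange, faster at −78 °C than metalation next to the acetals, then 1,2-addition of the aryllithium to the aldehyde whose acidic phenol is masked as its sodium salt; the carbinol centre is left uncontrolled because it becomes the trigonal methide carbon.

Step 18
Reactants: 28 the diol of step 17
Product: 29 3-bromo-5-(methoxymethoxy)-2-{(4-methylbenzenesulfonyl)[(2R,3R)-3-[3,5-bis(methoxymethoxy)phenyl]-7-(methoxymethoxy)-2-[4-(methoxymethoxy)phenyl]-2,3-dihydro-1-benzofuran-5-yl]methyl}phenol (both epimers at the sulfonyl carbon)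
Conditions: p-TolSO2H (2 equiv), CH2Cl2, 0 °C to rt
Reagents that add atoms: 4-methylbenzenesulfinic acid, Cc1ccc(cc1)S(=O)O
Why: As in step 13, and easier still, because the benzylic cation is stabilised by the ortho-hydroxyl and para-acetal oxygen of ring A and by O1' para on the primed ring.

Step 19
Reactants: 29 the sulfone of step 18; 12 (2S,5S)-1-{[4-(methoxymethoxy)phenyl]methyl}-2,5-dimethylthiolan-1-ium tetrafluoroborate
Product: 33 (2S,3S)-3-[(2R,3R)-3-[3,5-bis(methoxymethoxy)phenyl]-7-(methoxymethoxy)-2-[4-(methoxymethoxy)phenyl]-2,3-dihydro-1-benzofuran-5-yl]-4-bromo-6-(methoxymethoxy)-2-[4-(methoxymethoxy)phenyl]-2,3-dihydro-1-benzofuran, via quinone methide 30 (not isolated), via sulfonium ylide 31 (not isolated), via betaine 32 (not isolated)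
Conditions: 12 (1.5 equiv), Cs2CO3 (4 equiv), CH2Cl2, 0 °C to rt; chromatography
Reagents that add atoms: none
Why: Cs2CO3 deprotonates the phenol of 29, which expels p-toluenesulfinate to give quinone methide 30 (methide carbon = C3, already carrying the primed half), and deprotonates 12 to benzylide 31; the ylide carbon adds 1,4 to the methide carbon (C2–C3), ring A re-aromatises to phenoxide betaine 32, and the phenoxide displaces the thiolane from C2 (O1–C2). The closest known reaction type is the formal [4+1] annulation of quinone methides released from 2-(1-tosylalkyl)phenols with sulfur ylides, which gives trans-2,3-dihydrobenzofurans, combined with the ylide-transfer chemistry of C2-symmetric thiolanium benzylides known from epoxidation. The dihydrofuran ring closes 5-exo-tet with inversion at C2. C2 is set by the reagent, since the benzylide aryl turns away from the thiolane ring and the methyl group cis to the ylide carbon shields one lobe so that one ylide face adds, and C3 is set relative to C2 through the anti betaine that keeps the two aryl groups apart and closes to the trans ring, which with the (2S,5S) salt should be 2S,3S. The step needs C-attack at the methide carbon in preference to O-benzylation of the phenoxide or oligomerisation of the methide, and trans over cis closure; the non-nucleophilic tetrafluoroborate counter-ion, the easy sulfinate loss from a benzylic carbon para to the ring-A acetal oxygen and to O1', and the reversibility of betaine formation at so stabilised a methide should secure both. The primed centres are too remote to influence the outcome, and any diastereomer that stems from residual antipode of 23 is removed by chromatography at this stage.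

Step 20
Reactants: 2 4-(methoxymethoxy)benzaldehyde
Product: 34 2-{(E)-2-[4-(methoxymethoxy)phenyl]ethenyl}-4,4,5,5-tetramethyl-1,3,2-dioxaborolane
Conditions: CH2(Bpin)2, LiTMP (from 2,2,6,6-tetramethylpiperidine and n-BuLi), THF, 0 °C; then 2, −78 °C to rt; aq NH4Cl
Reagents that add atoms: bis(4,4,5,5-tetramethyl-1,3,2-dioxaborolan-2-yl)methane, CC1(C)OB(CB2OC(C)(C)C(C)(C)O2)OC1(C)C
Why: Boron–Wittig olefination, in which the lithiated geminal bis(boronate) adds to the aldehyde and syn-eliminates a borate to give the E alkenylboronate.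

Step 21
Reactants: 33 the bromide of step 19; 34 the E alkenylboronate of step 20
Product: 35 (2S,3S)-3-[(2R,3R)-3-[3,5-bis(methoxymethoxy)phenyl]-7-(methoxymethoxy)-2-[4-(methoxymethoxy)phenyl]-2,3-dihydro-1-benzofuran-5-yl]-6-(methoxymethoxy)-2-[4-(methoxymethoxy)phenyl]-4-{(E)-2-[4-(methoxymethoxy)phenyl]ethenyl}-2,3-dihydro-1-benzofuran
Conditions: Pd(OAc)2 (5 mol%), SPhos (10 mol%), K3PO4, toluene/H2O, 80 °C
Reagents that add atoms: none
Why: Suzuki–Miyaura coupling with retention of the E geometry; the biaryl dialkylphosphine ligand suits the ortho-substituted, electron-rich bromide, and the phosphate base should not epimerise C2 or C3.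

Step 22
Reactants: 35 the heptakis(methoxymethyl) ether of step 21
Product: 36 CNP0172909.1, (2S,3S)-3-[(2R,3R)-3-(3,5-dihydroxyphenyl)-7-hydroxy-2-(4-hydroxyphenyl)-2,3-dihydro-1-benzofuran-5-yl]-2-(4-hydroxyphenyl)-4-[(E)-2-(4-hydroxyphenyl)ethenyl]-2,3-dihydro-1-benzofuran-6-ol
Conditions: HCl (1.25 M in MeOH), THF, 0 °C to rt, argon, dark
Reagents that add atoms: none
Why: Acid-catalysed transacetalisation to methanol removes all seven MOM groups, the formaldehyde unit leaving as dimethoxymethane and not as free formaldehyde; dilute acid at low temperature is chosen to spare the stilbene and the benzylic C–O bonds.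

## Compound list

1 | 4-hydroxybenzaldehyde | O=Cc1ccc(O)cc1 | starting material
2 | 4-(methoxymethoxy)benzaldehyde | O=Cc1ccc(OCOC)cc1 | intermediate
3 | [4-(methoxymethoxy)phenyl]methanol | OCc1ccc(OCOC)cc1 | intermediate
4 | 1-(bromomethyl)-4-(methoxymethoxy)benzene | BrCc1ccc(OCOC)cc1 | intermediate
5 | (2S,5S)-hexane-2,5-diol | C[C@H](O)CC[C@H](C)O | starting material
6 | (2S,5S)-hexane-2,5-diyl dimethanesulfonate | C[C@H](OS(C)(=O)=O)CC[C@H](C)OS(C)(=O)=O | intermediate
7 | (2R,5R)-2,5-dimethylthiolane | C[C@@H]1CC[C@@H](C)S1 | intermediate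
8 | (2R,5R)-1-{[4-(methoxymethoxy)phenyl]methyl}-2,5-dimethylthiolan-1-ium tetrafluoroborate | C[C@@H]1CC[C@@H](C)[S+]1Cc1ccc(OCOC)cc1.F[B-](F)(F)F | intermediate
9 | (2R,5R)-hexane-2,5-diol | C[C@@H](O)CC[C@@H](C)O | starting material
10 | (2R,5R)-hexane-2,5-diyl dimethanesulfonate | C[C@@H](OS(C)(=O)=O)CC[C@@H](C)OS(C)(=O)=O | intermediate
11 | (2S,5S)-2,5-dimethylthiolane | C[C@H]1CC[C@H](C)S1 | intermediate
12 | (2S,5S)-1-{[4-(methoxymethoxy)phenyl]methyl}-2,5-dimethylthiolan-1-ium tetrafluoroborate | C[C@H]1CC[C@H](C)[S+]1Cc1ccc(OCOC)cc1.F[B-](F)(F)F | intermediate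
13 | 5-bromobenzene-1,3-diol (5-bromoresorcinol) | Oc1cc(O)cc(Br)c1 | starting material
14 | 1-bromo-3,5-bis(methoxymethoxy)benzene | COCOc1cc(Br)cc(OCOC)c1 | intermediate
15 | 5-bromo-2,3-dihydroxybenzaldehyde | O=Cc1cc(Br)cc(O)c1O | starting material
16 | 5-bromo-2-hydroxy-3-(methoxymethoxy)benzaldehyde | O=Cc1cc(Br)cc(OCOC)c1O | intermediate
17 | [3,5-bis(methoxymethoxy)phenyl]magnesium bromide (not isolated) | COCOc1cc([Mg]Br)cc(OCOC)c1 | intermediate
18 | 4-bromo-2-{[3,5-bis(methoxymethoxy)phenyl](hydroxy)methyl}-6-(methoxymethoxy)phenol, racemic | OC(c1cc(OCOC)cc(OCOC)c1)c1cc(Br)cc(OCOC)c1O | intermediate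
19 | 4-bromo-2-{[3,5-bis(methoxymethoxy)phenyl](4-methylbenzenesulfonyl)methyl}-6-(methoxymethoxy)phenol, racemic | Cc1ccc(cc1)S(=O)(=O)C(c1cc(OCOC)cc(OCOC)c1)c1cc(Br)cc(OCOC)c1O | intermediate
20 | 6-{[3,5-bis(methoxymethoxy)phenyl]methylidene}-4-bromo-2-(methoxymethoxy)cyclohexa-2,4-dien-1-one (quinone methide, not isolated) | O=C1C(OCOC)=CC(Br)=CC1=Cc1cc(OCOC)cc(OCOC)c1 | intermediate
21 | (2R,5R)-2,5-dimethylthiolan-1-ium-1-yl [4-(methoxymethoxy)phenyl]methanide (ylide of 8, not isolated) | C[C@@H]1CC[C@@H](C)[S+]1[CH-]c1ccc(OCOC)cc1 | intermediate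
22 | 4-bromo-2-{(1R,2S)-1-[3,5-bis(methoxymethoxy)phenyl]-2-[(2R,5R)-2,5-dimethylthiolan-1-ium-1-yl]-2-[4-(methoxymethoxy)phenyl]ethyl}-6-(methoxymethoxy)phenolate (anti betaine, not isolated) | [O-]c1c(OCOC)cc(Br)cc1[C@@H](c1cc(OCOC)cc(OCOC)c1)[C@@H](c1ccc(OCOC)cc1)[S+]1[C@H](C)CC[C@H]1C | intermediate
23 | (2R,3R)-3-[3,5-bis(methoxymethoxy)phenyl]-5-bromo-7-(methoxymethoxy)-2-[4-(methoxymethoxy)phenyl]-2,3-dihydro-1-benzofuran | Brc1cc(OCOC)c2c(c1)[C@@H](c1cc(OCOC)cc(OCOC)c1)[C@H](c1ccc(OCOC)cc1)O2 | intermediate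
24 | 2-bromo-4,6-dihydroxybenzaldehyde | O=Cc1c(Br)cc(O)cc1O | intermediate
25 | 2-bromo-6-hydroxy-4-(methoxymethoxy)benzaldehyde | O=Cc1c(Br)cc(OCOC)cc1O | intermediate
26 | sodium 3-bromo-2-formyl-5-(methoxymethoxy)phenolate (not isolated) | [Na+].[O-]c1cc(OCOC)cc(Br)c1C=O | intermediate
27 | {(2R,3R)-3-[3,5-bis(methoxymethoxy)phenyl]-7-(methoxymethoxy)-2-[4-(methoxymethoxy)phenyl]-2,3-dihydro-1-benzofuran-5-yl}lithium (not isolated) | [Li]c1cc(OCOC)c2c(c1)[C@@H](c1cc(OCOC)cc(OCOC)c1)[C@H](c1ccc(OCOC)cc1)O2 | intermediate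
28 | 3-bromo-2-{hydroxy[(2R,3R)-3-[3,5-bis(methoxymethoxy)phenyl]-7-(methoxymethoxy)-2-[4-(methoxymethoxy)phenyl]-2,3-dihydro-1-benzofuran-5-yl]methyl}-5-(methoxymethoxy)phenol, both carbinol epimers | Oc1cc(OCOC)cc(Br)c1C(O)c1cc(OCOC)c2c(c1)[C@@H](c1cc(OCOC)cc(OCOC)c1)[C@H](c1ccc(OCOC)cc1)O2 | intermediate
29 | 3-bromo-5-(methoxymethoxy)-2-{(4-methylbenzenesulfonyl)[(2R,3R)-3-[3,5-bis(methoxymethoxy)phenyl]-7-(methoxymethoxy)-2-[4-(methoxymethoxy)phenyl]-2,3-dihydro-1-benzofuran-5-yl]methyl}phenol, both epimers at the sulfonyl carbon | Oc1cc(OCOC)cc(Br)c1C(S(=O)(=O)c1ccc(C)cc1)c1cc(OCOC)c2c(c1)[C@@H](c1cc(OCOC)cc(OCOC)c1)[C@H](c1ccc(OCOC)cc1)O2 | intermediate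
30 | 3-bromo-5-(methoxymethoxy)-6-{[(2R,3R)-3-[3,5-bis(methoxymethoxy)phenyl]-7-(methoxymethoxy)-2-[4-(methoxymethoxy)phenyl]-2,3-dihydro-1-benzofuran-5-yl]methylidene}cyclohexa-2,4-dien-1-one (quinone methide, not isolated) | O=C1C=C(OCOC)C=C(Br)C1=Cc1cc(OCOC)c2c(c1)[C@@H](c1cc(OCOC)cc(OCOC)c1)[C@H](c1ccc(OCOC)cc1)O2 | intermediate
31 | (2S,5S)-2,5-dimethylthiolan-1-ium-1-yl [4-(methoxymethoxy)phenyl]methanide (ylide of 12, not isolated) | C[C@H]1CC[C@H](C)[S+]1[CH-]c1ccc(OCOC)cc1 | intermediate
32 | 3-bromo-2-{(1S,2R)-1-[(2R,3R)-3-[3,5-bis(methoxymethoxy)phenyl]-7-(methoxymethoxy)-2-[4-(methoxymethoxy)phenyl]-2,3-dihydro-1-benzofuran-5-yl]-2-[(2S,5S)-2,5-dimethylthiolan-1-ium-1-yl]-2-[4-(methoxymethoxy)phenyl]ethyl}-5-(methoxymethoxy)phenolate (anti betaine, not isolated) | [O-]c1cc(OCOC)cc(Br)c1[C@H](c1cc(OCOC)c2c(c1)[C@@H](c1cc(OCOC)cc(OCOC)c1)[C@H](c1ccc(OCOC)cc1)O2)[C@H](c1ccc(OCOC)cc1)[S+]1[C@@H](C)CC[C@@H]1C | intermediate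
33 | (2S,3S)-3-[(2R,3R)-3-[3,5-bis(methoxymethoxy)phenyl]-7-(methoxymethoxy)-2-[4-(methoxymethoxy)phenyl]-2,3-dihydro-1-benzofuran-5-yl]-4-bromo-6-(methoxymethoxy)-2-[4-(methoxymethoxy)phenyl]-2,3-dihydro-1-benzofuran | Brc1cc(OCOC)cc2c1[C@H](c1cc(OCOC)c3c(c1)[C@@H](c1cc(OCOC)cc(OCOC)c1)[C@H](c1ccc(OCOC)cc1)O3)[C@@H](c1ccc(OCOC)cc1)O2 | intermediate
34 | 2-{(E)-2-[4-(methoxymethoxy)phenyl]ethenyl}-4,4,5,5-tetramethyl-1,3,2-dioxaborolane | COCOc1ccc(/C=C/B2OC(C)(C)C(C)(C)O2)cc1 | intermediate
35 | heptakis(methoxymethyl) ether of the target, (2S,3S,2'R,3'R) | COCOc1ccc(/C=C/c2cc(OCOC)cc3c2[C@H](c2cc(OCOC)c4c(c2)[C@@H](c2cc(OCOC)cc(OCOC)c2)[C@H](c2ccc(OCOC)cc2)O4)[C@@H](c2ccc(OCOC)cc2)O3)cc1 | intermediate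
36 | CNP0172909.1, (2S,3S)-3-[(2R,3R)-3-(3,5-dihydroxyphenyl)-7-hydroxy-2-(4-hydroxyphenyl)-2,3-dihydro-1-benzofuran-5-yl]-2-(4-hydroxyphenyl)-4-[(E)-2-(4-hydroxyphenyl)ethenyl]-2,3-dihydro-1-benzofuran-6-ol | Oc1ccc(/C=C/c2cc(O)cc3c2[C@H](c2cc(O)c4c(c2)[C@@H](c2cc(O)cc(O)c2)[C@H](c2ccc(O)cc2)O4)[C@@H](c2ccc(O)cc2)O3)cc1 | target

## Summary

Total step count: 22.
Longest linear sequence: 10 steps (steps 1, 2, 3, 6, 14, 17, 18, 19, 21, 22).

## Steps most likely to fail

Step 19. The benzylide may discriminate poorly between its faces at a methide carbon that is flanked by the C4 bromine and the primed aryl group, or capture may be so slow that the methide oligomerises. The fallback sets out from 29 and gives up reagent control. Thiolane (tetrahydrothiophene) is benzylated with 4 in the presence of NaBF4 to the achiral and smaller salt 1-{[4-(methoxymethoxy)phenyl]methyl}thiolan-1-ium tetrafluoroborate F1. With Cs2CO3 in CH2Cl2 its ylide should annulate 29 to the trans ring in both absolute senses, giving 33 together with its (2R,3R,2'R,3'R) diastereomer F2. Because the primed centres are fixed, the two are diastereomers and should separate by chromatography on silica or by preparative HPLC. The route is rejoined at 33.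

Step 17. The bromine–lithium exchange on 23 may be accompanied by metalation next to the acetals or at the doubly benzylic C3'–H, and the aryllithium may exchange bromine with 26 instead of adding to its deactivated formyl group. The fallback sets out from 23 and avoids organolithium chemistry. Miyaura borylation (B2pin2, Pd(dppf)Cl2, KOAc, dioxane, 80 °C) should give 2-{(2R,3R)-3-[3,5-bis(methoxymethoxy)phenyl]-7-(methoxymethoxy)-2-[4-(methoxymethoxy)phenyl]-2,3-dihydro-1-benzofuran-5-yl}-4,4,5,5-tetramethyl-1,3,2-dioxaborolane F3. This is added to aldehyde 25 by rhodium-catalysed 1,2-addition of an arylboron reagent ([Rh(cod)Cl]2, t-Bu3P, K3PO4, dioxane/H2O, 60 °C), a reaction that tolerates the aryl bromide and the free phenol. The route is rejoined at 28.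

Step 22. During the sevenfold acetal cleavage the acid may protonate the electron-rich stilbene and trigger Friedel–Crafts closure onto the neighbouring primed ring (C4' and C6' are activated by the C7' hydroxyl), ionise the C2–O1 bond, or allow hydroxymethylation by released formaldehyde equivalents. The fallback sets out from 33 and moves the acid step ahead of the styrene. Methanolic HCl on 33 should give (2S,3S)-4-bromo-3-[(2R,3R)-3-(3,5-dihydroxyphenyl)-7-hydroxy-2-(4-hydroxyphenyl)-2,3-dihydro-1-benzofuran-5-yl]-2-(4-hydroxyphenyl)-2,3-dihydro-1-benzofuran-6-ol F4. Peracetylation (Ac2O, pyridine) gives its hexaacetate F5. A Heck reaction with commercial 4-acetoxystyrene (Pd(OAc)2, P(o-tol)3, Et3N, DMF, 100 °C) gives the heptaacetate of the target F6. Mild methanolysis (K2CO3, MeOH, 0 °C, argon) then frees the phenols under basic conditions, and the route is rejoined at 36.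

## Further compounds

F1 | step 19 | 1-{[4-(methoxymethoxy)phenyl]methyl}thiolan-1-ium tetrafluoroborate | COCOc1ccc(C[S+]2CCCC2)cc1.F[B-](F)(F)F
F2 | step 19 | (2R,3R)-3-[(2R,3R)-3-[3,5-bis(methoxymethoxy)phenyl]-7-(methoxymethoxy)-2-[4-(methoxymethoxy)phenyl]-2,3-dihydro-1-benzofuran-5-yl]-4-bromo-6-(methoxymethoxy)-2-[4-(methoxymethoxy)phenyl]-2,3-dihydro-1-benzofuran | Brc1cc(OCOC)cc2c1[C@@H](c1cc(OCOC)c3c(c1)[C@@H](c1cc(OCOC)cc(OCOC)c1)[C@H](c1ccc(OCOC)cc1)O3)[C@H](c1ccc(OCOC)cc1)O2
F3 | step 17 | 2-{(2R,3R)-3-[3,5-bis(methoxymethoxy)phenyl]-7-(methoxymethoxy)-2-[4-(methoxymethoxy)phenyl]-2,3-dihydro-1-benzofuran-5-yl}-4,4,5,5-tetramethyl-1,3,2-dioxaborolane | CC1(C)OB(OC1(C)C)c1cc(OCOC)c2c(c1)[C@@H](c1cc(OCOC)cc(OCOC)c1)[C@H](c1ccc(OCOC)cc1)O2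
F4 | step 22 | (2S,3S)-4-bromo-3-[(2R,3R)-3-(3,5-dihydroxyphenyl)-7-hydroxy-2-(4-hydroxyphenyl)-2,3-dihydro-1-benzofuran-5-yl]-2-(4-hydroxyphenyl)-2,3-dihydro-1-benzofuran-6-ol | Brc1cc(O)cc2c1[C@H](c1cc(O)c3c(c1)[C@@H](c1cc(O)cc(O)c1)[C@H](c1ccc(O)cc1)O3)[C@@H](c1ccc(O)cc1)O2
F5 | step 22 | hexaacetate of F4 | Brc1cc(OC(C)=O)cc2c1[C@H](c1cc(OC(C)=O)c3c(c1)[C@@H](c1cc(OC(C)=O)cc(OC(C)=O)c1)[C@H](c1ccc(OC(C)=O)cc1)O3)[C@@H](c1ccc(OC(C)=O)cc1)O2
F6 | step 22 | heptaacetate of the target | CC(=O)Oc1ccc(/C=C/c2cc(OC(C)=O)cc3c2[C@H](c2cc(OC(C)=O)c4c(c2)[C@@H](c2cc(OC(C)=O)cc(OC(C)=O)c2)[C@H](c2ccc(OC(C)=O)cc2)O4)[C@@H](c2ccc(OC(C)=O)cc2)O3)cc1
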